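A direct plan would condense the MOM-protected 5-prenyl-2,4-dihydroxyacetophenone A1 with the chromene aldehyde A2, epoxidise the chalcone,
rearrange it with acid to the isoflavone A3, reduce A3 by asymmetric transfer hydrogenation to the cis-isoflavan-4-ol A4 and remove the 4-OH.
Its weakest steps would be: (i) the nuclear prenylations that make A1 and A2, where ring position and C- versus O-alkylation would be left to chance;
(ii) the acid step that would rearrange the epoxide and strip three MOM groups with an ortho-prenylphenol and a chromene present (chroman closure, addition);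
(iii) the removal of the C4 oxygen from A4 in hot alkaline borohydride, where the quinone methide could tautomerise to the isoflav-3-ene and erase C3,
a centre that would itself rest on a dynamic kinetic resolution; a carbonyl would be carried through four steps only to be deleted.

**Plan of the new route**
Retrosynthesis cuts the two silyl ethers, then the C6–prenyl bond (Stille), then ring D back to a 2′-O-(1,1-dimethylpropargyl) ether (Claisen cascade).
The key step then cuts C3–C1′ and C4–C4a together, opening ring C to a (2R)-1-aryl-3-aryloxypropan-2-ol, which falls apart into an aryl Grignard reagent and an (R)-glycidyl aryl ether, both from 4-bromoresorcinol.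
The feature that allows this: C3 carries ring B and lies between C2 (on O1) and C4 (on C4a, para to O7), so the core is the aryl-shifted, Friedel–Crafts-closed isomer of that open-chain alcohol; O2′ and O4′, ortho and para to C1′, make ring B a strong bridging group.
Rings A and B are bought; ring C arises in step 6 and ring D in step 7.
No nuclear prenylation occurs (bromine fixes C6, and O2′ carries the chromene carbons from the start), no acid is used once an alkene exists (fluoride is the last reagent), and C4 never bears oxygen.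
C3 comes stereospecifically from a bought (R)-oxirane.

Key step: step 6

Assumption (remark on the chemistry): one equivalent of an electrophile is taken to react with 4-bromoresorcinol mainly at the hydroxyl para to bromine, the ortho-bromo hydroxyl being hindered; steps 1 and 3 rest on this.

**Route**

Step 1
Reactants: 1 4-bromoresorcinol (4-bromobenzene-1,3-diol); 2 (R)-glycidyl 3-nitrobenzenesulfonate
Product: 3 (R)-2-bromo-5-(oxiran-2-ylmethoxy)phenol
Conditions: 1 (1.5 equiv), K2CO3 (1.0 equiv), DMF, 0 °C → rt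
Reagents that add atoms: (R)-glycidyl 3-nitrobenzenesulfonate, O=S(=O)(OC[C@H]1CO1)c1cccc([N+](=O)[O-])c1
Why: Williamson etherification in which the hydroxyl para to bromine should react in preference to the shielded ortho-bromo hydroxyl, and in which the arenesulfonate is displaced at CH2 without touching the oxirane carbon, so the (R) centre of 2 is carried over unchanged.

Step 2
Reactants: 3 (R)-2-bromo-5-(oxiran-2-ylmethoxy)phenol; 4 chlorotriisopropylsilane
Product: 5 (R)-[2-bromo-5-(oxiran-2-ylmethoxy)phenoxy]triisopropylsilane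
Conditions: i-Pr3SiCl (1.2 equiv), imidazole, DMF, rt
Reagents that add atoms: chlorotriisopropylsilane, CC(C)[Si](Cl)(C(C)C)C(C)C
Why: O-silylation of the remaining phenol gives the future O7 a base- and Grignard-stable donor group that keeps C4a (para to it) nucleophilic and falls to fluoride at the end.

Step 3
Reactants: 1 4-bromoresorcinol; 4 chlorotriisopropylsilane
Product: 6 2-bromo-5-[(triisopropylsilyl)oxy]phenol
Conditions: i-Pr3SiCl (1.0 equiv), imidazole, CH2Cl2, 0 °C
Reagents that add atoms: chlorotriisopropylsilane, CC(C)[Si](Cl)(C(C)C)C(C)C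
Why: mono-silylation with a bulky silyl chloride should take the unhindered hydroxyl para to bromine (the future O4′) and leave the ortho-bromo hydroxyl (the future O2′) free, which tells the two ring-B oxygens apart in one step.

Step 4
Reactants: 6 2-bromo-5-[(triisopropylsilyl)oxy]phenol; 7 3-chloro-3-methylbut-1-yne
Product: 8 {4-bromo-3-[(2-methylbut-3-yn-2-yl)oxy]phenoxy}triisopropylsilane
Conditions: DBU, CuCl2 (1 mol %), MeCN, 0 °C → rt
Reagents that add atoms: 3-chloro-3-methylbut-1-yne, CC(C)(Cl)C#C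
Why: copper-catalysed propargylic etherification, which alkylates even hindered phenols at the tertiary carbon through a copper-bound propargyl/allenylidene electrophile, puts all five carbons of ring D on O2′.

Step 5
Reactants: 8 {4-bromo-3-[(2-methylbut-3-yn-2-yl)oxy]phenoxy}triisopropylsilane; 5 (R)-[2-bromo-5-(oxiran-2-ylmethoxy)phenoxy]triisopropylsilane
Product: 10 (2R)-1-[4-bromo-3-(triisopropylsilyloxy)phenoxy]-3-{2-[(2-methylbut-3-yn-2-yl)oxy]-4-(triisopropylsilyloxy)phenyl}propan-2-ol, via diorganomagnesium species 9 (not isolated)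
Conditions: 8 (1.3 equiv), i-PrMgCl (1.35 equiv), THF, 0 °C; Mg, LiCl, 40 °C; then CuI (10 mol %), 5 (1.0 equiv), −30 → 0 °C; aq. NH4Cl
Reagents that add atoms: none
Why: copper-catalysed SN2 opening of a terminal epoxide by an aryl Grignard reagent at the unsubstituted carbon; the alkyne is first turned into its magnesium acetylide, which cannot quench the aryl–magnesium bond and does not transfer from copper, and the oxirane carbon is not attacked, so the carbinol is (R).

Step 6
Reactants: 10 (2R)-1-[4-bromo-3-(triisopropylsilyloxy)phenoxy]-3-{2-[(2-methylbut-3-yn-2-yl)oxy]-4-(triisopropylsilyloxy)phenyl}propan-2-ol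
Product: 13 (3R)-6-bromo-3-{2-[(2-methylbut-3-yn-2-yl)oxy]-4-(triisopropylsilyloxy)phenyl}-7-(triisopropylsilyloxy)chromane, via triflate 11 (not isolated), via phenonium ion 12 (not isolated)
Conditions: Tf2O (1.15 equiv), 2,6-di-tert-butyl-4-methylpyridine (2.5 equiv), CH2Cl2 (0.01 M), −78 → 0 °C
Reagents that add atoms: none
Why: Proposed new method: O-triflation makes the secondary carbinol a leaving group that is expelled with anchimeric assistance by ring B, whose C1′ attacks the carbinol carbon from the back to give a spiro-cyclopropyl phenonium ion; the tethered ring A then opens this ion at its CH2 carbon through C4a, so that ring B has moved from C4 to C3 and ring C is closed in the same operation. The closest known reaction types are the stereospecific 1,2-aryl shift of β-arylalkyl sulfonates through phenonium ions and the dehydrative Friedel–Crafts arylation of β-aryl alcohols and epoxides through such ions, here made intramolecular. Ring C closes by 6-exo-tet Friedel–Crafts alkylation (C4–C4a); attack on the secondary carbon would give a strained five-membered ring and is further disfavoured by the electron-withdrawing aryloxymethyl group on that carbon. C3 is the only stereocentre and is set by inversion of the (R)-carbinol carbon in the aryl-bridging step; the ring closure does not touch it, and the CIP priorities make the product (3R). The step needs aryl participation to outrun participation by the ortho ether oxygen and hydride shift, which the ortho/para oxygen donors of ring B, the hindered tertiary-alkyl ether and the low temperature should secure. It also needs attack by C4a and not C8, which is secured because C4a is para to the silyloxy group while C8 is flanked by two oxygens.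

Step 7
Reactants: 13 (3R)-6-bromo-3-{2-[(2-methylbut-3-yn-2-yl)oxy]-4-(triisopropylsilyloxy)phenyl}-7-(triisopropylsilyloxy)chromane
Product: 16 (3R)-6-bromo-3-[2,2-dimethyl-5-(triisopropylsilyloxy)-2H-chromen-8-yl]-7-(triisopropylsilyloxy)chromane, via allenylphenol 14 (not isolated), via o-quinone methide 15 (not isolated)
Conditions: o-xylene, 140 °C
Reagents that add atoms: none
Why: aromatic propargyl Claisen cascade ([3,3] shift, enolisation, [1,5]-H shift, oxa-6π electrocyclisation) that can only go to C3′, the one free ortho position of O2′ because C1′ carries the chroman, and that leaves C3 untouched under neutral thermal conditions.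

Step 8
Reactants: 16 (3R)-6-bromo-3-[2,2-dimethyl-5-(triisopropylsilyloxy)-2H-chromen-8-yl]-7-(triisopropylsilyloxy)chromane; 17 tributyl(3-methylbut-2-en-1-yl)stannane
Product: 18 (3R)-3-[2,2-dimethyl-5-(triisopropylsilyloxy)-2H-chromen-8-yl]-6-(3-methylbut-2-en-1-yl)-7-(triisopropylsilyloxy)chromane
Conditions: Pd(PPh3)4 (10 mol %), DMF, 100 °C
Reagents that add atoms: tributyl(3-methylbut-2-en-1-yl)stannane, CC(C)=CC[Sn](CCCC)(CCCC)CCCC
Why: Stille coupling at the only C–Br bond puts the prenyl group on C6 by construction, reductive elimination at the less substituted allyl terminus giving the linear isomer, and the hindered chromene alkene is inert.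

Step 9
Reactants: 18 (3R)-3-[2,2-dimethyl-5-(triisopropylsilyloxy)-2H-chromen-8-yl]-6-(3-methylbut-2-en-1-yl)-7-(triisopropylsilyloxy)chromane
Product: 19 (3R)-3-(5-hydroxy-2,2-dimethyl-2H-chromen-8-yl)-6-(3-methylbut-2-en-1-yl)chroman-7-ol (target)
Conditions: Bu4NF (2.5 equiv), THF, 0 °C; aq. NH4Cl
Reagents that add atoms: none
Why: fluoride cleavage of both aryl silyl ethers frees O7 and O4′ without acid, so neither the ortho-prenylphenol nor the chromene can cyclise or add, and C3 (not acidic, not benzylic to a leaving group) is not at risk.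

**Compound list**
1 | 4-bromoresorcinol | Oc1ccc(Br)c(O)c1 | starting material
2 | (R)-glycidyl 3-nitrobenzenesulfonate | O=S(=O)(OC[C@H]1CO1)c1cccc([N+](=O)[O-])c1 | starting material
3 | (R)-2-bromo-5-(oxiran-2-ylmethoxy)phenol | Oc1cc(OC[C@H]2CO2)ccc1Br | intermediate
4 | chlorotriisopropylsilane | CC(C)[Si](Cl)(C(C)C)C(C)C | starting material
5 | (R)-[2-bromo-5-(oxiran-2-ylmethoxy)phenoxy]triisopropylsilane | CC(C)[Si](Oc1cc(OC[C@H]2CO2)ccc1Br)(C(C)C)C(C)C | intermediate
6 | 2-bromo-5-[(triisopropylsilyl)oxy]phenol | Oc1cc(O[Si](C(C)C)(C(C)C)C(C)C)ccc1Br | intermediate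
7 | 3-chloro-3-methylbut-1-yne | CC(C)(Cl)C#C | starting material
8 | {4-bromo-3-[(2-methylbut-3-yn-2-yl)oxy]phenoxy}triisopropylsilane | C#CC(C)(C)Oc1cc(O[Si](C(C)C)(C(C)C)C(C)C)ccc1Br | intermediate
9 | diorganomagnesium species from 8 (aryl magnesium bromide and magnesium acetylide) | Cl[Mg]C#CC(C)(C)Oc1cc(O[Si](C(C)C)(C(C)C)C(C)C)ccc1[Mg]Br | intermediate
10 | (2R)-1-[4-bromo-3-(triisopropylsilyloxy)phenoxy]-3-{2-[(2-methylbut-3-yn-2-yl)oxy]-4-(triisopropylsilyloxy)phenyl}propan-2-ol | C#CC(C)(C)Oc1cc(O[Si](C(C)C)(C(C)C)C(C)C)ccc1C[C@@H](O)COc1ccc(Br)c(O[Si](C(C)C)(C(C)C)C(C)C)c1 | intermediate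
11 | trifluoromethanesulfonate of 10 (2R) | C#CC(C)(C)Oc1cc(O[Si](C(C)C)(C(C)C)C(C)C)ccc1C[C@@H](OS(=O)(=O)C(F)(F)F)COc1ccc(Br)c(O[Si](C(C)C)(C(C)C)C(C)C)c1 | intermediate
12 | aryl-bridged phenonium ion (spiro[2.5]octadienyl cation, drawn as the silyloxocarbenium form) | C#CC(C)(C)OC1=CC(=[O+][Si](C(C)C)(C(C)C)C(C)C)C=CC12C[C@H]2COc1ccc(Br)c(O[Si](C(C)C)(C(C)C)C(C)C)c1 | intermediate
13 | (3R)-6-bromo-3-{2-[(2-methylbut-3-yn-2-yl)oxy]-4-(triisopropylsilyloxy)phenyl}-7-(triisopropylsilyloxy)chromane | C#CC(C)(C)Oc1cc(O[Si](C(C)C)(C(C)C)C(C)C)ccc1[C@@H]1COc2cc(O[Si](C(C)C)(C(C)C)C(C)C)c(Br)cc2C1 | intermediate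
14 | allenylphenol: 6-[(3R)-6-bromo-7-(triisopropylsilyloxy)chroman-3-yl]-2-(3-methylbuta-1,2-dien-1-yl)-3-(triisopropylsilyloxy)phenol | CC(C)=C=Cc1c(O)c([C@@H]2COc3cc(O[Si](C(C)C)(C(C)C)C(C)C)c(Br)cc3C2)ccc1O[Si](C(C)C)(C(C)C)C(C)C | intermediate
15 | o-quinone methide: 2-[(3R)-6-bromo-7-(triisopropylsilyloxy)chroman-3-yl]-6-(3-methylbut-2-en-1-ylidene)-5-(triisopropylsilyloxy)cyclohexa-2,4-dien-1-one | CC(C)=CC=C1C(=O)C([C@@H]2COc3cc(O[Si](C(C)C)(C(C)C)C(C)C)c(Br)cc3C2)=CC=C1O[Si](C(C)C)(C(C)C)C(C)C | intermediate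
16 | (3R)-6-bromo-3-[2,2-dimethyl-5-(triisopropylsilyloxy)-2H-chromen-8-yl]-7-(triisopropylsilyloxy)chromane | CC1(C)C=Cc2c(O[Si](C(C)C)(C(C)C)C(C)C)ccc([C@@H]3COc4cc(O[Si](C(C)C)(C(C)C)C(C)C)c(Br)cc4C3)c2O1 | intermediate
17 | tributyl(3-methylbut-2-en-1-yl)stannane | CC(C)=CC[Sn](CCCC)(CCCC)CCCC | starting material
18 | (3R)-3-[2,2-dimethyl-5-(triisopropylsilyloxy)-2H-chromen-8-yl]-6-(3-methylbut-2-en-1-yl)-7-(triisopropylsilyloxy)chromane | CC(C)=CCc1cc2c(cc1O[Si](C(C)C)(C(C)C)C(C)C)OC[C@@H](c1ccc(O[Si](C(C)C)(C(C)C)C(C)C)c3c1OC(C)(C)C=C3)C2 | intermediate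
19 | (3R)-3-(5-hydroxy-2,2-dimethyl-2H-chromen-8-yl)-6-(3-methylbut-2-en-1-yl)chroman-7-ol | CC(C)=CCc1cc2c(cc1O)OC[C@@H](c1ccc(O)c3c1OC(C)(C)C=C3)C2 | target

**Count and risks**
Total steps: 9. Longest linear sequence: 7 steps (1 → 3 → 5 → 10 → 13 → 16 → 18 → 19; the branch through 6 and 8 is equally long).

Steps most likely to fail:

1. Step 6 (proposed new method). The ionisation may be diverted before ring A captures the bridged ion: the ortho ether oxygen may take part with loss of the tertiary propargyl group, a hydride may shift to give a benzylic cation, or the ion may be opened at the secondary carbon. The fallback uses known chemistry, sets out from 8 and comes back at 13. The Grignard reagent from 8 (made as in step 5) would be added to ethylene oxide (CuI cat.) to give the 2-arylethanol F1. F1 would be oxidised (TEMPO, PhI(OAc)2, MeCN/H2O) to the arylacetic acid F2, and F2 joined (t-BuCOCl, Et3N; then lithiated (R)-4-benzyl-1,3-oxazolidin-2-one) to the imide F3. In parallel, commercial 5-bromo-2,4-dihydroxybenzaldehyde would be silylated at the non-chelated 4-hydroxyl to the silyl ether F4, allylated at O-2 to the allyl ether F5, reduced (NaBH4) to the benzyl alcohol F6 and brominated (CBr4, PPh3) to the benzyl bromide F7. Evans alkylation of the sodium enolate of F3 (NaN(SiMe3)2, THF, −78 °C) with F7 would set C3 anti to the auxiliary benzyl group in the alkylated imide F8. LiBH4 would then give the primary alcohol F9, Pd(PPh3)4 and morpholine would remove the allyl group to give the phenol F10, and Mitsunobu etherification (PPh3, DIAD) would close ring C to 13.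

2. Step 5. Proton transfer from residual alkyne to the aryl–magnesium bond, sluggish magnesium insertion into the electron-rich bromide, or binding of the copper by the acetylide may leave the epoxide unopened. The fallback sets out from 6 and comes back at 10; it forms the aryl–CH2 bond before the propargyl ether exists. Phenol 6 would be protected (MeOCH2Cl, i-Pr2NEt) as the MOM ether F11, whose plain Grignard reagent (Mg, THF; CuI cat.) would open 5 to the MOM-protected alcohol F12. Methanolysis (HCl cat., MeOH) would give the phenol F13, and copper-catalysed propargylation with 7 (DBU, CuCl2), which takes the phenol and not the secondary alcohol, would give 10.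

3. Step 1. Alkylation at the wrong hydroxyl, double alkylation or opening of the oxirane by the phenoxide may erode the yield of the single mono-ether. The fallback sets out from 2 and comes back at 5, replacing steps 1 and 2. Commercial 5-(benzyloxy)-2-bromophenol, in which the two oxygens are already told apart, would be silylated with 4 to the silyl benzyl diether F14 and debenzylated (BCl3, pentamethylbenzene, CH2Cl2, −78 °C) to the phenol F15. F15 would then be alkylated with 2 (K2CO3, DMF) to give 5.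

**Further compounds**
F1 | step 6 | 2-{2-[(2-methylbut-3-yn-2-yl)oxy]-4-[(triisopropylsilyl)oxy]phenyl}ethan-1-ol | OCCc1ccc(O[Si](C(C)C)(C(C)C)C(C)C)cc1OC(C)(C)C#C
F2 | step 6 | {2-[(2-methylbut-3-yn-2-yl)oxy]-4-[(triisopropylsilyl)oxy]phenyl}acetic acid | OC(=O)Cc1ccc(O[Si](C(C)C)(C(C)C)C(C)C)cc1OC(C)(C)C#C
F3 | step 6 | (4R)-4-benzyl-3-({2-[(2-methylbut-3-yn-2-yl)oxy]-4-[(triisopropylsilyl)oxy]phenyl}acetyl)-1,3-oxazolidin-2-one | O=C(Cc1ccc(O[Si](C(C)C)(C(C)C)C(C)C)cc1OC(C)(C)C#C)N1C(=O)OC[C@H]1Cc1ccccc1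
F4 | step 6 | 5-bromo-2-hydroxy-4-[(triisopropylsilyl)oxy]benzaldehyde | O=Cc1cc(Br)c(O[Si](C(C)C)(C(C)C)C(C)C)cc1O
F5 | step 6 | 5-bromo-2-(prop-2-en-1-yloxy)-4-[(triisopropylsilyl)oxy]benzaldehyde | O=Cc1cc(Br)c(O[Si](C(C)C)(C(C)C)C(C)C)cc1OCC=C
F6 | step 6 | {5-bromo-2-(prop-2-en-1-yloxy)-4-[(triisopropylsilyl)oxy]phenyl}methanol | OCc1cc(Br)c(O[Si](C(C)C)(C(C)C)C(C)C)cc1OCC=C
F7 | step 6 | [2-bromo-4-(bromomethyl)-5-(prop-2-en-1-yloxy)phenoxy]triisopropylsilane | BrCc1cc(Br)c(O[Si](C(C)C)(C(C)C)C(C)C)cc1OCC=C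
F8 | step 6 | (4R)-4-benzyl-3-[(2R)-3-{5-bromo-2-(prop-2-en-1-yloxy)-4-[(triisopropylsilyl)oxy]phenyl}-2-{2-[(2-methylbut-3-yn-2-yl)oxy]-4-[(triisopropylsilyl)oxy]phenyl}propanoyl]-1,3-oxazolidin-2-one | O=C([C@@H](c1ccc(O[Si](C(C)C)(C(C)C)C(C)C)cc1OC(C)(C)C#C)Cc1cc(Br)c(O[Si](C(C)C)(C(C)C)C(C)C)cc1OCC=C)N1C(=O)OC[C@H]1Cc1ccccc1
F9 | step 6 | (2R)-3-{5-bromo-2-(prop-2-en-1-yloxy)-4-[(triisopropylsilyl)oxy]phenyl}-2-{2-[(2-methylbut-3-yn-2-yl)oxy]-4-[(triisopropylsilyl)oxy]phenyl}propan-1-ol | OC[C@@H](c1ccc(O[Si](C(C)C)(C(C)C)C(C)C)cc1OC(C)(C)C#C)Cc1cc(Br)c(O[Si](C(C)C)(C(C)C)C(C)C)cc1OCC=C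
F10 | step 6 | 4-bromo-2-[(2R)-3-hydroxy-2-{2-[(2-methylbut-3-yn-2-yl)oxy]-4-[(triisopropylsilyl)oxy]phenyl}propyl]-5-[(triisopropylsilyl)oxy]phenol | OC[C@@H](c1ccc(O[Si](C(C)C)(C(C)C)C(C)C)cc1OC(C)(C)C#C)Cc1cc(Br)c(O[Si](C(C)C)(C(C)C)C(C)C)cc1O
F11 | step 5 | [4-bromo-3-(methoxymethoxy)phenoxy]triisopropylsilane | COCOc1cc(O[Si](C(C)C)(C(C)C)C(C)C)ccc1Br
F12 | step 5 | (2R)-1-[4-bromo-3-(triisopropylsilyloxy)phenoxy]-3-[2-(methoxymethoxy)-4-(triisopropylsilyloxy)phenyl]propan-2-ol | COCOc1cc(O[Si](C(C)C)(C(C)C)C(C)C)ccc1C[C@@H](O)COc1ccc(Br)c(O[Si](C(C)C)(C(C)C)C(C)C)c1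
F13 | step 5 | 2-{(2R)-3-[4-bromo-3-(triisopropylsilyloxy)phenoxy]-2-hydroxypropyl}-5-(triisopropylsilyloxy)phenol | Oc1cc(O[Si](C(C)C)(C(C)C)C(C)C)ccc1C[C@@H](O)COc1ccc(Br)c(O[Si](C(C)C)(C(C)C)C(C)C)c1
F14 | step 1 | [5-(benzyloxy)-2-bromophenoxy]triisopropylsilane | CC(C)[Si](Oc1cc(OCc2ccccc2)ccc1Br)(C(C)C)C(C)C
F15 | step 1 | 4-bromo-3-[(triisopropylsilyl)oxy]phenol | Oc1ccc(Br)c(O[Si](C(C)C)(C(C)C)C(C)C)c1
A1 | direct plan | 1-[2,4-bis(methoxymethoxy)-5-(3-methylbut-2-en-1-yl)phenyl]ethan-1-one | CC(=O)c1cc(CC=C(C)C)c(OCOC)cc1OCOC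
A2 | direct plan | 5-(methoxymethoxy)-2,2-dimethyl-2H-chromene-8-carbaldehyde | O=Cc1ccc(OCOC)c2C=CC(C)(C)Oc12
A3 | direct plan | 7-hydroxy-3-(5-hydroxy-2,2-dimethyl-2H-chromen-8-yl)-6-(3-methylbut-2-en-1-yl)-4H-chromen-4-one | CC(C)=CCc1cc2c(cc1O)occ(-c1ccc(O)c3C=CC(C)(C)Oc13)c2=O
A4 | direct plan | (3R,4R)-3-(5-hydroxy-2,2-dimethyl-2H-chromen-8-yl)-6-(3-methylbut-2-en-1-yl)chromane-4,7-diol | CC(C)=CCc1cc2c(cc1O)OC[C@@H](c1ccc(O)c3C=CC(C)(C)Oc13)[C@H]2O
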